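**Retrosynthetic overview**

1. Target ⇒ inversion at C4 of the 2,4-cis 4,5-diol (Mitsunobu, then saponification, which also frees the 4'-phenol).
2. cis-Diol ⇒ fluoride removal of a di-tert-butylsilylene bridge between O4 and O5.
3. Key disconnection: ring C (O1–C2 and C3–C4) and the six-membered dioxasilin ring (O4–Si) are opened together, to an aryloxysilanol salicylaldehyde plus 4-acetoxystyrene. A chiral Brønsted acid sets C2; the tether sets C4 cis.
4. Silanol aldehyde ⇒ silylation of the less hindered OH of the C-prenylated aldehyde ⇒ 2,6-dihydroxy-4-methoxybenzaldehyde and prenyl bromide.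
5. Ring order: rings A and B are bought; the dioxasilin ring and ring C form in one operation; the dioxasilin ring is then removed.

Assumptions: 2,6-dihydroxy-4-methoxybenzaldehyde 1 is bought as a catalogue compound, and the catalyst enantiomer that leads to the (2S,4S) adduct in step 3 is assigned by a test reaction.

**Route**

Step 1
Reactants: 1 2,6-dihydroxy-4-methoxybenzaldehyde; 2 prenyl bromide (1-bromo-3-methylbut-2-ene)
Product: 3 2,6-dihydroxy-4-methoxy-3-(3-methylbut-2-en-1-yl)benzaldehyde
Conditions: 2 (1.0 equiv), KOH (10% aq.), 0 °C to rt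
Reagents that add atoms: prenyl bromide (2), CC(C)=CCBr
Why: Phenoxide C-alkylation (ortho-C-prenylation of a phloroglucinol-type ring) is favoured in water, and because C3 and C5 of 1 are equivalent only one mono-C-prenyl isomer can form; no stereocenter is made.

Step 2
Reactants: 3 2,6-dihydroxy-4-methoxy-3-(3-methylbut-2-en-1-yl)benzaldehyde; 4 di-tert-butylsilyl bis(trifluoromethanesulfonate)
Product: 6 6-{[di-tert-butyl(hydroxy)silyl]oxy}-2-hydroxy-4-methoxy-3-(3-methylbut-2-en-1-yl)benzaldehyde, via aryloxysilyl triflate 5 (not isolated)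
Conditions: 4 (1.05 equiv), 2,6-lutidine (2.5 equiv), CH2Cl2, −78 to −40 °C; then H2O, 0 °C
Reagents that add atoms: di-tert-butylsilyl bis(trifluoromethanesulfonate) (4), CC(C)(C)[Si](OS(=O)(=O)C(F)(F)F)(OS(=O)(=O)C(F)(F)F)C(C)(C)C; water, O
Why: O-Silylation then hydrolysis: the very bulky silyl ditriflate reacts irreversibly at the OH flanked by H and not at the OH buttressed between the formyl and prenyl groups, which fixes which oxygen later becomes O5 and which O1, and water turns the remaining Si–OTf into a stable di-tert-butylsilanol; no stereocenter is made.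

Step 3
Reactants: 6 6-{[di-tert-butyl(hydroxy)silyl]oxy}-2-hydroxy-4-methoxy-3-(3-methylbut-2-en-1-yl)benzaldehyde; 7 4-acetoxystyrene (4-ethenylphenyl acetate)
Product: 9 (2S,4S)-4'-acetoxy-4,5-O-(di-tert-butylsilanediyl)-7-methoxy-8-(3-methylbut-2-en-1-yl)flavan-4,5-diol (2,4-cis; Si bridges O4 and O5), via cyclic silyl hemiacetal 8 (not isolated)
Conditions: 7 (3 equiv), 3,3'-bis(2,4,6-triisopropylphenyl)-1,1'-binaphthalene-2,2'-diyl N-(trifluoromethanesulfonyl)phosphoramide (10 mol %, the one enantiomer that gives the 2S,4S adduct), 4 Å molecular sieves, toluene, 0 °C to rt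
Reagents that add atoms: 4-acetoxystyrene (7), CC(=O)Oc1ccc(C=C)cc1
Why: Proposed new method: the acid closes the silanol onto the formyl group (hemiacetal 8) and ionises it to a silicon-bridged benzodioxasilinylium ion, an O-protonated ortho-quinone methide that is ion-paired and hydrogen-bonded through O1–H to the chiral phosphoramide anion and adds the styrene in an endo inverse-electron-demand oxa-[4+2] cycloaddition, so the dioxasilin ring and ring C form in the same operation, the catalyst choosing the face (C2 = S) and the in-plane O4–Si tether plus the endo mode placing O4 cis to the aryl group (C4 = S); the closest known reaction types are the chiral N-triflylphosphoramide-catalysed [4+2] cycloaddition of in situ formed ortho-quinone methides with styrenes and the acid-mediated salicylaldehyde/orthoformate/styrene synthesis of 4-alkoxyflavans.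

Step 4
Reactants: 9 (2S,4S)-4'-acetoxy-4,5-O-(di-tert-butylsilanediyl)-7-methoxy-8-(3-methylbut-2-en-1-yl)flavan-4,5-diol
Product: 10 (2S,4S)-4'-acetoxy-7-methoxy-8-(3-methylbut-2-en-1-yl)flavan-4,5-diol (2,4-cis)
Conditions: HF·pyridine, pyridine, THF, 0 °C
Reagents that add atoms: none
Why: Fluoride-mediated desilylation cleaves only the two Si–O bonds, so both C–O bonds and hence C2 (S) and C4 (S) are retained, and the pyridine-buffered conditions leave the aryl acetate, the prenyl group and the ionisable benzylic alcohol intact.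

Step 5
Reactants: 10 (2S,4S)-4'-acetoxy-7-methoxy-8-(3-methylbut-2-en-1-yl)flavan-4,5-diol; 11 4-nitrobenzoic acid
Product: 13 (2S,4R)-4,5,4'-trihydroxy-7-methoxy-8-(3-methylbut-2-en-1-yl)flavan (2,4-trans; the target), via trans 4-nitrobenzoate 12 (not isolated)
Conditions: PPh3, diisopropyl azodicarboxylate, 11 (1.5 equiv each), THF, −20 to 0 °C; then LiOH, THF/H2O, 0 °C; AcOH to pH 7
Reagents that add atoms: 4-nitrobenzoic acid (11), O=C(O)c1ccc(cc1)[N+](=O)[O-]
Why: Mitsunobu reaction: the C4 alkoxyphosphonium is displaced by 4-nitrobenzoate with inversion (4S to 4R; any ortho-quinone methide formed by ionisation is also captured axially, anti to the equatorial 2-aryl group, giving the same trans ester, whose alkyl oxygen comes from the carboxylate), and saponification by acyl–oxygen cleavage in water, not alcohol, then frees O4–H and the 4'-phenol without touching C2 or C4.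

**Compound list**

1 | 2,6-dihydroxy-4-methoxybenzaldehyde | COc1cc(O)c(C=O)c(O)c1 | starting material
2 | prenyl bromide (1-bromo-3-methylbut-2-ene) | CC(C)=CCBr | starting material
3 | 2,6-dihydroxy-4-methoxy-3-(3-methylbut-2-en-1-yl)benzaldehyde | COc1cc(O)c(C=O)c(O)c1CC=C(C)C | intermediate
4 | di-tert-butylsilyl bis(trifluoromethanesulfonate) | CC(C)(C)[Si](OS(=O)(=O)C(F)(F)F)(OS(=O)(=O)C(F)(F)F)C(C)(C)C | starting material
5 | 6-{[di-tert-butyl(trifluoromethanesulfonyloxy)silyl]oxy}-2-hydroxy-4-methoxy-3-(3-methylbut-2-en-1-yl)benzaldehyde (forms in the flask in step 2) | COc1cc(O[Si](OS(=O)(=O)C(F)(F)F)(C(C)(C)C)C(C)(C)C)c(C=O)c(O)c1CC=C(C)C | intermediate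
6 | 6-{[di-tert-butyl(hydroxy)silyl]oxy}-2-hydroxy-4-methoxy-3-(3-methylbut-2-en-1-yl)benzaldehyde | COc1cc(O[Si](O)(C(C)(C)C)C(C)(C)C)c(C=O)c(O)c1CC=C(C)C | intermediate
7 | 4-acetoxystyrene (4-ethenylphenyl acetate) | CC(=O)Oc1ccc(C=C)cc1 | starting material
8 | 2,2-di-tert-butyl-7-methoxy-6-(3-methylbut-2-en-1-yl)-4H-1,3,2-benzodioxasilin-4,5-diol (either configuration at C4; forms in the flask in step 3) | COc1cc2O[Si](C(C)(C)C)(C(C)(C)C)OC(O)c2c(O)c1CC=C(C)C | intermediate
9 | (2S,4S)-4'-acetoxy-4,5-O-(di-tert-butylsilanediyl)-7-methoxy-8-(3-methylbut-2-en-1-yl)flavan-4,5-diol (2,4-cis) | COc1cc(O3)c2c(c1CC=C(C)C)O[C@H](c1ccc(OC(C)=O)cc1)C[C@@H]2O[Si]3(C(C)(C)C)C(C)(C)C | intermediate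
10 | (2S,4S)-4'-acetoxy-7-methoxy-8-(3-methylbut-2-en-1-yl)flavan-4,5-diol (2,4-cis) | COc1cc(O)c2c(c1CC=C(C)C)O[C@H](c1ccc(OC(C)=O)cc1)C[C@@H]2O | intermediate
11 | 4-nitrobenzoic acid | O=C(O)c1ccc(cc1)[N+](=O)[O-] | starting material
12 | (2S,4R)-4'-acetoxy-5-hydroxy-7-methoxy-8-(3-methylbut-2-en-1-yl)flavan-4-yl 4-nitrobenzoate (2,4-trans; forms in the flask in step 5) | COc1cc(O)c2c(c1CC=C(C)C)O[C@H](c1ccc(OC(C)=O)cc1)C[C@H]2OC(=O)c1ccc(cc1)[N+](=O)[O-] | intermediate
13 | (2S,4R)-4,5,4'-trihydroxy-7-methoxy-8-(3-methylbut-2-en-1-yl)flavan (2,4-trans) | COc1cc(O)c2c(c1CC=C(C)C)O[C@H](c1ccc(O)cc1)C[C@H]2O | target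

**Step count and risks**

Total steps: 5. Longest linear sequence: 5 steps (1 → 3 → 6 → 9 → 10 → 13).

The three steps most likely to fail are step 3, step 5 and step 2, in that order.

Step 3 is a new reaction. The ee may be low, the weakly nucleophilic styrene may add slowly, the prenyl alkene of a second molecule may compete for the cation, and the acid may close the free O–H onto the neighbouring prenyl group to give a dimethylchroman. The fallback gives up catalytic control and resolves instead, setting out from 6. The same cyclodehydration/cycloaddition with achiral diphenyl phosphate (10 mol %) gives the racemic cis cycloadduct F1, and HF·pyridine then gives the racemic cis-diol F2. The Mitsunobu reaction of F2 is run with (S)-2-methoxy-2-phenylacetic acid in place of 11, which gives two trans esters: the (2S,4R) O-methylmandelate F3 and its (2R,4S) diastereomer F4. These are separated by chromatography or crystallisation, and LiOH in THF/H2O on F3 comes back to the route at 13.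

Step 5 may leak into elimination to the flav-3-ene or into C4–C6 coupling of the very electron-rich benzylic system instead of clean displacement. The fallback sets out from 10 and replaces substitution by equilibration. LiOH in THF/H2O removes the acetate to give the cis-triol F5. Catalytic pyridinium p-toluenesulfonate in dilute THF/H2O at rt then ionises C4 reversibly, and water re-adds axially, anti to the equatorial 2-aryl group, which should favour the trans isomer; this comes back to the route at 13, and recovered F5 is recycled.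

Step 2 may suffer because the aryloxysilyl triflate can activate its own formyl group, a cationic species that can attack the prenyl alkene, or because silylation is less selective than expected. The fallback sets out from 3 and avoids Lewis-acidic silicon. Di-tert-butylchlorosilane and imidazole in DMF give the aryloxy(di-tert-butyl)silane F6, again at the less hindered OH. Hydrolytic oxidation of its Si–H bond with water and catalytic [RuCl2(p-cymene)]2 in MeCN then comes back to the route at 6.

**Further compounds**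

F1 | step 3 | racemic 2,4-cis 4'-acetoxy-4,5-O-(di-tert-butylsilanediyl)-7-methoxy-8-(3-methylbut-2-en-1-yl)flavan-4,5-diol (9 plus its enantiomer) | COc1cc(O3)c2c(c1CC=C(C)C)O[C@H](c1ccc(OC(C)=O)cc1)C[C@@H]2O[Si]3(C(C)(C)C)C(C)(C)C.COc1cc(O3)c2c(c1CC=C(C)C)O[C@@H](c1ccc(OC(C)=O)cc1)C[C@H]2O[Si]3(C(C)(C)C)C(C)(C)C
F2 | step 3 | racemic 2,4-cis 4'-acetoxy-7-methoxy-8-(3-methylbut-2-en-1-yl)flavan-4,5-diol (10 plus its enantiomer) | COc1cc(O)c2c(c1CC=C(C)C)O[C@H](c1ccc(OC(C)=O)cc1)C[C@@H]2O.COc1cc(O)c2c(c1CC=C(C)C)O[C@@H](c1ccc(OC(C)=O)cc1)C[C@H]2O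
F3 | step 3 | (2S,4R)-4'-acetoxy-5-hydroxy-7-methoxy-8-(3-methylbut-2-en-1-yl)flavan-4-yl (S)-2-methoxy-2-phenylacetate | COc1cc(O)c2c(c1CC=C(C)C)O[C@H](c1ccc(OC(C)=O)cc1)C[C@H]2OC(=O)[C@@H](OC)c1ccccc1
F4 | step 3 | (2R,4S)-4'-acetoxy-5-hydroxy-7-methoxy-8-(3-methylbut-2-en-1-yl)flavan-4-yl (S)-2-methoxy-2-phenylacetate | COc1cc(O)c2c(c1CC=C(C)C)O[C@@H](c1ccc(OC(C)=O)cc1)C[C@@H]2OC(=O)[C@@H](OC)c1ccccc1
F5 | step 5 | (2S,4S)-4,5,4'-trihydroxy-7-methoxy-8-(3-methylbut-2-en-1-yl)flavan (2,4-cis) | COc1cc(O)c2c(c1CC=C(C)C)O[C@H](c1ccc(O)cc1)C[C@@H]2O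
F6 | step 2 | 6-[(di-tert-butylsilyl)oxy]-2-hydroxy-4-methoxy-3-(3-methylbut-2-en-1-yl)benzaldehyde | COc1cc(O[SiH](C(C)(C)C)C(C)(C)C)c(C=O)c(O)c1CC=C(C)C
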